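**Retrosynthetic overview**
- The target is the (2S)-flavanone; the last step only frees the 3′-OH from its silyl ether.
- The pyranone ring (O1, C2, C3, C4, C4a, C8a) is grown from the five-membered furanone ring of a racemic 2-aryl-2-(iodomethyl)benzofuran-3(2H)-one by a radical 1,2-acyl shift. The planar C2 radical is then reduced on one face by a homochiral thiol, so both enantiomers of the precursor converge on (2S).
- Enabling feature: C2 carries both O1 and the B-ring aryl, so a radical at C2 is benzylic and α-oxygenated, and the neighbouring C4 aryl ketone accepts a CH2 radical placed on C2 (this CH2 becomes C3).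
- The precursor comes from C2-iodomethylation and Pd α-arylation (C2–C1′ bond, B ring) of 4,6-dimethoxy-7-prenylbenzofuran-3(2H)-one.
- That furanone comes from a salicylaldehyde and a sulfoxonium methylide, after ortho-formylation and C-prenylation of 3,5-dimethoxyphenol. Ring order: A ring (bought), furanone, B ring attached, furanone expanded to pyranone.

Key step: step 8

Remark: the stereodescriptor of the SMILES is read as (2S) (CIP order O1 > C1′ > C3 > H). Which antipode of the thiol catalyst gives this sense is to be fixed by screening both.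

**Step 1**
Reactants: 1 3,5-dimethoxyphenol
Product: 2 3,5-dimethoxy-2-(3-methylbut-2-en-1-yl)phenol
Conditions: NaH (1.0 equiv), toluene, 0 °C; prenyl bromide (1.0 equiv), 0 °C to rt
Reagents that add atoms: prenyl bromide (1-bromo-3-methylbut-2-ene), CC(C)=CCBr
Why: C-alkylation of a sodium phenoxide as a tight ion pair in a non-polar solvent should favour the ortho carbon (both ortho positions are equivalent), and no acid is present that could cyclise the ortho-prenylphenol.

**Step 2**
Reactants: 2 3,5-dimethoxy-2-(3-methylbut-2-en-1-yl)phenol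
Product: 3 2-hydroxy-4,6-dimethoxy-3-(3-methylbut-2-en-1-yl)benzaldehyde
Conditions: MgCl2, Et3N, (CH2O)n, MeCN, reflux; aq. citric acid work-up
Reagents that add atoms: paraformaldehyde (as formaldehyde), C=O
Why: Magnesium-phenoxide-directed ortho-formylation should go only to the single free ortho position and is non-acidic, so the prenyl group is not touched.

**Step 3**
Reactants: 3 2-hydroxy-4,6-dimethoxy-3-(3-methylbut-2-en-1-yl)benzaldehyde
Product: 4 racemic 4,6-dimethoxy-7-(3-methylbut-2-en-1-yl)-2,3-dihydrobenzofuran-3-ol
Conditions: Me3S(O)I (2.5 equiv), NaH (2.5 equiv), DMSO, rt then 50 °C; H2O quench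
Reagents that add atoms: trimethylsulfoxonium iodide, C[S+](C)(C)=O.[I-]
Why: Corey–Chaykovsky epoxidation of the aldehyde followed by 5-exo-tet opening of the terminal epoxide carbon by the ortho phenoxide should close the furan ring; the carbinol centre is racemic and is removed in step 4.

**Step 4**
Reactants: 4 racemic 4,6-dimethoxy-7-(3-methylbut-2-en-1-yl)-2,3-dihydrobenzofuran-3-ol
Product: 5 4,6-dimethoxy-7-(3-methylbut-2-en-1-yl)benzofuran-3(2H)-one
Conditions: TPAP (5 mol %), NMO (1.5 equiv), 4 Å MS, CH2Cl2, rt
Reagents that add atoms: none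
Why: Ley–Griffith oxidation of the secondary benzylic alcohol is neutral, which should avoid acid-induced dehydration to the benzofuran and leave the prenyl alkene alone.

**Step 5**
Reactants: 6 5-bromo-2-methoxyphenol
Product: 7 (5-bromo-2-methoxyphenoxy)triisopropylsilane
Conditions: TIPSCl (1.1 equiv), imidazole (2 equiv), DMF, rt
Reagents that add atoms: triisopropylsilyl chloride, CC(C)[Si](Cl)(C(C)C)C(C)C
Why: Standard silylation of a phenol; the TIPS ether should survive the phosphate and carbonate bases and the radical step and come off under buffered fluoride.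

**Step 6**
Reactants: 5 4,6-dimethoxy-7-(3-methylbut-2-en-1-yl)benzofuran-3(2H)-one and 7 (5-bromo-2-methoxyphenoxy)triisopropylsilane
Product: 8 racemic 4,6-dimethoxy-2-{4-methoxy-3-[(triisopropylsilyl)oxy]phenyl}-7-(3-methylbut-2-en-1-yl)benzofuran-3(2H)-one
Conditions: Pd(OAc)2 (3 mol %), XPhos (6 mol %), K3PO4 (2.5 equiv), toluene, 90 °C, Ar; degassed aq. NH4Cl work-up, used at once
Reagents that add atoms: none
Why: Pd-catalysed ketone α-arylation (Buchwald–Hartwig-type enolate arylation) should form C2–C1′, and the product rests as a stabilised 3-oxidobenzofuran that resists a second arylation; C2 is racemic, which does not matter because step 8 erases it.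

**Step 7**
Reactants: 8 racemic 4,6-dimethoxy-2-{4-methoxy-3-[(triisopropylsilyl)oxy]phenyl}-7-(3-methylbut-2-en-1-yl)benzofuran-3(2H)-one
Product: 9 racemic 2-(iodomethyl)-4,6-dimethoxy-2-{4-methoxy-3-[(triisopropylsilyl)oxy]phenyl}-7-(3-methylbut-2-en-1-yl)benzofuran-3(2H)-one
Conditions: K2CO3 (1.5 equiv), CH2I2 (6 equiv), acetone, 45 °C, dark, Ar
Reagents that add atoms: diiodomethane, ICI
Why: C-alkylation of the soft, aryl-stabilised enolate with a soft alkyl iodide should build the quaternary C2 (racemic), and the large excess of CH2I2 suppresses a second displacement.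

**Step 8**
Reactants: 9 racemic 2-(iodomethyl)-4,6-dimethoxy-2-{4-methoxy-3-[(triisopropylsilyl)oxy]phenyl}-7-(3-methylbut-2-en-1-yl)benzofuran-3(2H)-one
Product: 13 (2S)-5,7-dimethoxy-2-{4-methoxy-3-[(triisopropylsilyl)oxy]phenyl}-8-(3-methylbut-2-en-1-yl)chroman-4-one, via primary alkyl radical 10 (not isolated), via cyclopropyloxy radical 11 (not isolated), via ring-expanded benzylic radical 12 (not isolated)
Conditions: (Me3Si)3SiH (1.3 equiv) and homochiral cysteine-peptide thiol (10 mol %, antipode by screening) added slowly, AIBN (10 mol %), PhH (0.01 M), 60 °C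
Reagents that add atoms: none
Why: Proposed new method: the silyl radical abstracts iodine from either enantiomer of 9 to give primary radical 10, which adds 3-exo-trig to the C3 aryl ketone (alkoxy radical 11) and then cleaves the old C2–C3 bond, so the CH2 carbon is inserted between C2 and C=O and the five-membered furanone becomes the six-membered pyranone radical 12 (Dowd–Beckwith 1,2-acyl shift). The closest known reaction types are the stannane- or silane-mediated Dowd–Beckwith ring expansion of 2-halomethyl cyclic ketones and enantioselective hydrogen-atom transfer from homochiral thiols to prochiral benzylic or α-heteroatom radicals under polarity-reversal catalysis; what is new is their union on a 2-arylbenzofuran-3(2H)-one, with the aryl group and O1 (instead of an ester) stabilising the rearranged radical. The pyranone is not closed from a chain: it arises by 3-exo-trig attack on C=O and β-scission of the ring-fusion bond of 11, a net one-carbon 5→6 ring expansion. Radical 12 is planar at C2, which erases the configuration of 9 (stereoconvergence), and the only stereocentre is then set under catalyst control when the thiol S–H delivers hydrogen to the Re face of C2 (O1 > C1′ > C3) to give (2S); the silane is too weak a donor towards the stabilised radical 12 and only regenerates the thiol. The step needs the acyl shift to outrun premature reduction of 10, a 1,2-aryl (neophyl) shift of the B ring and 6-exo addition of 12 to the prenyl alkene; the benzylic, α-oxygenated, 4′-methoxy-stabilised radical 12 should make the β-scission fast and irreversible, the hydrogen donors are kept dilute, and the alkanethiol should trap 12 faster than it can cyclise.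

**Step 9**
Reactants: 13 (2S)-5,7-dimethoxy-2-{4-methoxy-3-[(triisopropylsilyl)oxy]phenyl}-8-(3-methylbut-2-en-1-yl)chroman-4-one
Product: 14 (2S)-2-(3-hydroxy-4-methoxyphenyl)-5,7-dimethoxy-8-(3-methylbut-2-en-1-yl)chroman-4-one
Conditions: TBAF (1.1 equiv), AcOH (1.2 equiv), THF, 0 °C
Reagents that add atoms: none
Why: Fluoride cleavage of the aryl silyl ether, buffered with acetic acid so that no basic phenoxide or enolate can open the pyranone by retro-oxa-Michael reaction; C2 should stay untouched.

**Compound list**
1 | 3,5-dimethoxyphenol | COc1cc(O)cc(OC)c1 | starting material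
2 | 3,5-dimethoxy-2-(3-methylbut-2-en-1-yl)phenol | COc1cc(O)c(CC=C(C)C)c(OC)c1 | intermediate
3 | 2-hydroxy-4,6-dimethoxy-3-(3-methylbut-2-en-1-yl)benzaldehyde | O=Cc1c(O)c(CC=C(C)C)c(OC)cc1OC | intermediate
4 | racemic 4,6-dimethoxy-7-(3-methylbut-2-en-1-yl)-2,3-dihydrobenzofuran-3-ol | OC1COc2c1c(OC)cc(OC)c2CC=C(C)C | intermediate
5 | 4,6-dimethoxy-7-(3-methylbut-2-en-1-yl)benzofuran-3(2H)-one | O=C1COc2c1c(OC)cc(OC)c2CC=C(C)C | intermediate
6 | 5-bromo-2-methoxyphenol | COc1ccc(Br)cc1O | starting material
7 | (5-bromo-2-methoxyphenoxy)triisopropylsilane | COc1ccc(Br)cc1O[Si](C(C)C)(C(C)C)C(C)C | intermediate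
8 | racemic 4,6-dimethoxy-2-{4-methoxy-3-[(triisopropylsilyl)oxy]phenyl}-7-(3-methylbut-2-en-1-yl)benzofuran-3(2H)-one | O=C1C(c2ccc(OC)c(O[Si](C(C)C)(C(C)C)C(C)C)c2)Oc2c1c(OC)cc(OC)c2CC=C(C)C | intermediate
9 | racemic 2-(iodomethyl)-4,6-dimethoxy-2-{4-methoxy-3-[(triisopropylsilyl)oxy]phenyl}-7-(3-methylbut-2-en-1-yl)benzofuran-3(2H)-one | O=C1C(CI)(c2ccc(OC)c(O[Si](C(C)C)(C(C)C)C(C)C)c2)Oc2c1c(OC)cc(OC)c2CC=C(C)C | intermediate
10 | primary alkyl radical (C2–CH2 radical of the furanone, not isolated) | O=C1C([CH2])(c2ccc(OC)c(O[Si](C(C)C)(C(C)C)C(C)C)c2)Oc2c1c(OC)cc(OC)c2CC=C(C)C | intermediate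
11 | cyclopropyloxy radical (cyclopropane C2–C3–CH2 fused to the furan ring, not isolated) | [O]C12CC1(c1ccc(OC)c(O[Si](C(C)C)(C(C)C)C(C)C)c1)Oc1c(CC=C(C)C)c(OC)cc(OC)c12 | intermediate
12 | ring-expanded benzylic radical (4-oxochroman-2-yl radical, not isolated) | O=C1C[C](c2ccc(OC)c(O[Si](C(C)C)(C(C)C)C(C)C)c2)Oc2c1c(OC)cc(OC)c2CC=C(C)C | intermediate
13 | (2S)-5,7-dimethoxy-2-{4-methoxy-3-[(triisopropylsilyl)oxy]phenyl}-8-(3-methylbut-2-en-1-yl)chroman-4-one | COc1ccc([C@@H]2CC(=O)c3c(OC)cc(OC)c(CC=C(C)C)c3O2)cc1O[Si](C(C)C)(C(C)C)C(C)C | intermediate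
14 | (2S)-2-(3-hydroxy-4-methoxyphenyl)-5,7-dimethoxy-8-(3-methylbut-2-en-1-yl)chroman-4-one | COc1ccc([C@@H]2CC(=O)c3c(OC)cc(OC)c(CC=C(C)C)c3O2)cc1O | target

**Step count and risks**
Total steps: 9. Longest linear sequence: 8 (steps 1–4 and 6–9).

Steps most likely to fail:

1. Step 8 (Proposed new method). The facial discrimination in the hydrogen-atom transfer may be insufficient, the product may racemise by reversible hydrogen abstraction at C2 by thiyl radicals, or the primary radical may be quenched before the acyl shift. The fallback uses known chemistry and sets out from 9. A classical Dowd–Beckwith ring expansion (Bu3SnH by syringe pump, AIBN, PhH, 80 °C) should give the racemic silyl-protected flavanone F1. Kinetic resolution of F1 by Rh-catalysed asymmetric transfer hydrogenation (Cp*RhCl(TsDPEN), HCO2H/Et3N, EtOAc, rt; the catalyst antipode that reduces the (2R)-ketone faster) should convert the (2R)-enantiomer into the cis-(2R,4R)-flavan-4-ol F2. The unreacted (2S)-ketone is compound 13, where the route is rejoined, at the cost of at most half of the material.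

2. Step 7. The ambident enolate may be alkylated on oxygen, or a second enolate may displace the remaining iodide to give a methylene-bridged dimer. The fallback sets out from 8. An aldol reaction with aqueous formaldehyde (cat. Et3N, THF, 0 °C) should give the 2-(hydroxymethyl) ketone F3. Appel iodination of F3 (PPh3, I2, imidazole, toluene, 60 °C) comes back to the route at 9.

3. Step 1. Alkylation may occur at the para carbon or at oxygen instead of the ortho carbon, and over-alkylation is possible. The fallback sets out from 1. Protection (MOMCl, i-Pr2NEt, CH2Cl2) gives the methoxymethyl ether F4. Directed ortho-lithiation between OMOM and OMe (n-BuLi, TMEDA, THF, 0 °C), transmetalation (CuBr·SMe2) and prenyl bromide should give the prenylated methoxymethyl ether F5. Mild acetal cleavage of F5 (cat. HCl, MeOH, 40 °C, monitored closely) comes back to the route at 2.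

**Further compounds**
F1 | step 8 | racemic 5,7-dimethoxy-2-{4-methoxy-3-[(triisopropylsilyl)oxy]phenyl}-8-(3-methylbut-2-en-1-yl)chroman-4-one | COc1ccc(C2CC(=O)c3c(OC)cc(OC)c(CC=C(C)C)c3O2)cc1O[Si](C(C)C)(C(C)C)C(C)C
F2 | step 8 | (2R,4R)-5,7-dimethoxy-2-{4-methoxy-3-[(triisopropylsilyl)oxy]phenyl}-8-(3-methylbut-2-en-1-yl)chroman-4-ol (2,4-cis) | COc1ccc([C@H]2C[C@@H](O)c3c(OC)cc(OC)c(CC=C(C)C)c3O2)cc1O[Si](C(C)C)(C(C)C)C(C)C
F3 | step 7 | racemic 2-(hydroxymethyl)-4,6-dimethoxy-2-{4-methoxy-3-[(triisopropylsilyl)oxy]phenyl}-7-(3-methylbut-2-en-1-yl)benzofuran-3(2H)-one | O=C1C(CO)(c2ccc(OC)c(O[Si](C(C)C)(C(C)C)C(C)C)c2)Oc2c1c(OC)cc(OC)c2CC=C(C)C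
F4 | step 1 | 1,3-dimethoxy-5-(methoxymethoxy)benzene | COCOc1cc(OC)cc(OC)c1
F5 | step 1 | 1,5-dimethoxy-3-(methoxymethoxy)-2-(3-methylbut-2-en-1-yl)benzene | COCOc1cc(OC)cc(OC)c1CC=C(C)C
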